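The runs come from a simulation with constants of no real substance.

If two mirror-image substrates are consumed on one catalyst and do not interconvert, dividing the fractional rate of loss of one by that of the other makes time drop out.

| setting | north | north-west | flask |
|---|---|---|---|
| left-handed substrate | 0.10 M | 0.10 M | 0.10 M |
| right-handed substrate | 0.10 M | 0.10 M | 0.10 M |
| gas | 35 mM (held) | 35 mM (held) | 35 mM (held) |
| free catalyst | 0.25 mM | 1 mM | 0.50 mM |
| racemization catalyst | 1.3 mM | 1.3 mM | 1.3 mM |
| remark | run made earlier | run made earlier |  |
| time |  |  | 12 h |

| run | time / h | left-handed product / % | right-handed product / % |
|---|---|---|---|
| north | 0.500 | 0.8 | 0.9 |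
| north | 1.00 | 4.3 | 1.7 |
| north | 1.50 | 7.2 | 3.6 |
| north | 2.50 | 12.9 | 5.8 |
| north | 4.00 | 20.5 | 10.9 |
| north | 8.00 | 35.4 | 20.0 |
| north-west | 0.500 | 4.5 | 2.4 |
| north-west | 1.33 | 13.5 | 6.4 |
| north-west | 2.50 | 25.3 | 12.7 |
| north-west | 4.00 | 36.8 | 21.3 |
| north-west | 6.00 | 46.1 | 30.8 |
| north-west | 8.00 | 49.8 | 38.5 |

(standard deviation of a reading: 0.3 percentage points)

- left-handed product and right-handed product together, in percent of the left-handed substrate and right-handed substrate charged together, at 12 h
- excess of left-handed product over right-handed product in the product at 12 h
- whether the exchange between left-handed substrate and right-handed substrate keeps pace with the reaction: how far the product's excess at 12 h gets from its value without exchange to its value with instant exchange (above 80% keeps pace, below 20% hardly takes part, else lags behind)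

- free catalyst is single-handed; left-handed substrate and right-handed substrate are mirror images of each other, charged as a racemate, each of them at the stated concentration
- the analysis behind the earlier runs scatters by 0.3 percentage points, standard deviation
- at the start none of the gas is in solution
- an excess is the difference of the two amounts in percent of their sum
- an excess is below zero if the other one leads

That ratio is the selectivity factor s: the logarithm of the fraction of left-handed substrate left, over the same for right-handed substrate, each of its own charge, or d ln c(left-handed substrate)/d ln c(right-handed substrate). It reads 2.40 in north-west at 4.00 h, and 2.41 in north at 8.00 h.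

Two views dispute the flask. The exchanger says 1.3 mM of racemization catalyst keeps the substrates equal, so the product's excess holds at (s−1)/(s+1), a ceiling of 41.2%; north at 2.50 h already shows 38.0%.

The resolver says each substrate goes its own way. In north-west at 4.00 h, 26.4% of the left-handed substrate stands against 57.4% of the right-handed, which is far from equal. North, with twice the time, reads the same s. Taking the flask to stand near north-west's last reading, 23.0% of the right-handed substrate left gives 2.94% of the left-handed, so an excess of about 11.5%. That is an estimate and no bound: s and that reading both come from runs charged with 1.3 mM of racemization catalyst. I side with the resolver and expect an excess near that figure.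

The forecast says 90%, 12% and hardly takes part, on the ground that “Only late north-west points exceed the no-exchange line”.

The flask gives 88.7% with an excess of 13.0%, 10% of the way: the exchange hardly takes part.

    coupling partner + free catalyst + left-handed substrate → free catalyst + left-handed product (k = 433 /M²/min)
    coupling partner + free catalyst + right-handed substrate → free catalyst + right-handed product (k = 190 /M²/min)
    left-handed substrate + racemization catalyst ⇌ right-handed substrate + racemization catalyst, rate k3*[racemization catalyst]*[left-handed substrate] forward; the back reaction follows from the equilibrium constant (k = 0.891 /M/min)
    gas ⇌ coupling partner, rate k4*(csat - [coupling partner]) (kL = 0.0243 /min)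
    2 racemization catalyst → spent catalyst (k = 4.33 /M/min)

The exchanger's view fits the flask's early stretch: at 1.20 h, with 12.3% reacted, the substrates differ by 4.95% and the product's excess is 36.9%. At 12.0 h the flask holds 11.0% of its racemization catalyst, and with that decay struck out the excess is 19.7%. Applied to the flask's 19% of right-handed substrate left, s gives 1.91% of the left-handed, and 3.3% stands there. In the neighbour with 2.00 mM of free catalyst, 0.24% of right-handed substrate left gives an unexchanged excess of 0.121%, and that neighbour shows 3.23%.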